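## Retrosynthetic overview
1. The last bond is C3–C1′, made by Stille coupling of a 3-chloro core ester with the (1E,3E,5S)-dienylstannane. The stannane comes from (S)-2-methylbutan-1-ol by Wittig, Corey–Fuchs and hydrostannation.
2. C5(OH)(CO2Me) comes from a C5 exocyclic methylene: dihydroxylation anti to the 6-acetoxy group, then CH2OH → CO2H → CO2Me.
3. The carbocycle is closed at C7–C7a by Parham cyclisation of a bromopyridine onto a dioxolanone carbonyl. This step also expels the auxiliary and frees the 6-OH.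
4. The key bond is C5–C6: an intermolecular aldol of the lithium enolate of the (R)-lactic acid/pivalaldehyde dioxolanone with 4-acetyl-5-bromo-2-chloropyridine sets C6, and dehydration follows.
5. Ring order: the pyridine is bought, then a temporary dioxolanone ring is made, then the five-membered carbocycle, which is the only ring of the target that is built.

Assumption: the SMILES is taken as drawn, which means (5R,6S) in the core with 5-OH trans to 6-OAc, (5S) in the side chain and both alkenes E. Locants follow cyclopenta[c]pyridine numbering (C1, N2, C3, C4, C4a, C5, C6, C7, C7a).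

## Route

### Fragment A (pyridyl ketone)

Step 1
Reactants: 1 5-bromo-2-chloropyridine
Product: 3 1-(5-bromo-2-chloropyridin-4-yl)ethan-1-one, via 4-lithio-5-bromo-2-chloropyridine 2 (not isolated)
Conditions: LiN(iPr)2 (LDA, 1.05 equiv), THF, −78 °C, 45 min; MeC(O)N(OMe)Me, −78 → −40 °C; AcOH
Reagents that add atoms: N-methoxy-N-methylacetamide, CC(=O)N(C)OC
Why: Directed ortho-lithiation followed by Weinreb ketone synthesis, in which LDA removes the C4 proton next to bromine at −78 °C (too cold for halogen dance or pyridyne formation) and the Weinreb amide transfers one acetyl group without over-addition; no stereocentre is formed.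

### Fragment B (chiral lactate enolate precursor)

Step 2
Reactants: 4 (R)-lactic acid
Product: 5 (2R,5R)-2-tert-butyl-5-methyl-1,3-dioxolan-4-one (cis)
Conditions: t-BuCHO (1.5 equiv), p-TsOH·H2O (cat.), H2SO4 (cat.), pentane, reflux, Dean–Stark; recrystallise from pentane, −78 °C
Reagents that add atoms: pivalaldehyde, CC(C)(C)C=O
Why: Acid-catalysed acetalisation (first stage of Seebach's self-regeneration of stereocentres), in which the lactate centre steers the new acetal centre to the cis isomer (about 4:1 under equilibration) and crystallisation gives pure (2R,5R)-5.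

### Union and core

Step 3 (key step)
Reactants: 5 (2R,5R)-2-tert-butyl-5-methyl-1,3-dioxolan-4-one (1.3 equiv); 3 1-(5-bromo-2-chloropyridin-4-yl)ethan-1-one
Product: 7 (2R,5S)-5-[1-(5-bromo-2-chloropyridin-4-yl)-1-hydroxyethyl]-2-tert-butyl-5-methyl-1,3-dioxolan-4-one (both carbinol epimers), via lithium enolate 6 (not isolated)
Conditions: LDA (1.35 equiv), THF, −78 °C, 40 min; 3 in THF, −78 °C, 2 h; AcOH in THF at −78 °C
Reagents that add atoms: none
Why: Intermolecular lithium-enolate aldol addition, in which enolisation erases the lactate centre but the acetal centre survives and its tert-butyl group shields one face of planar 6, so the ketone carbonyl is attacked anti to it (typically >95:5) and the quaternary carbon that becomes (6S) is set; the new carbinol centre may be a mixture because step 4 makes it sp2, and the cold acidic quench prevents retro-aldol.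

Step 4
Reactants: 7 aldol adduct
Product: 8 (2R,5S)-5-[1-(5-bromo-2-chloropyridin-4-yl)ethenyl]-2-tert-butyl-5-methyl-1,3-dioxolan-4-one
Conditions: SOCl2 (3 equiv), pyridine, 0 °C → rt
Reagents that add atoms: none
Why: E2-type dehydration through the chlorosulfite, in which only the methyl group carries β-hydrogens (the neighbouring carbon is quaternary), so the 1,1-disubstituted alkene is the sole regioisomer, both carbinol epimers converge and the two remaining stereocentres are untouched.

Step 5
Reactants: 8 alkenyl dioxolanone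
Product: 10 (6S)-3-chloro-6-hydroxy-6-methyl-5-methylidene-5,6-dihydro-7H-cyclopenta[c]pyridin-7-one, via pyridin-3-yllithium 9 (not isolated)
Conditions: n-BuLi (1.05 equiv), THF/Et2O, −100 °C, 10 min, then −78 °C, 30 min; AcOH, −78 °C → rt
Reagents that add atoms: none
Why: Parham cyclisation, in which Br/Li exchange on the electron-poor bromopyridine outruns carbonyl or ring addition at −100 °C, the aryllithium sits next to the activated acylal carbonyl and closes the five-membered ring (5-exo-trig), and the auxiliary leaves as pivalaldehyde to unveil the tertiary alcohol without touching C6.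

Step 6
Reactants: 10 hydroxy ketone
Product: 11 (6S)-3-chloro-6-methyl-5-methylidene-7-oxo-6,7-dihydro-5H-cyclopenta[c]pyridin-6-yl acetate
Conditions: Ac2O (3 equiv), DMAP (0.5 equiv), Et3N (4 equiv), CH2Cl2, rt
Reagents that add atoms: acetic anhydride, CC(=O)OC(C)=O
Why: DMAP-catalysed acylation of the only hydroxyl present, placed here so that the two tertiary alcohols of the target never have to be told apart; C6 has no α-hydrogen and cannot epimerise.

Step 7
Reactants: 11 allylic acetate
Product: 12 (5S,6S)-3-chloro-5-hydroxy-5-(hydroxymethyl)-6-methyl-7-oxo-6,7-dihydro-5H-cyclopenta[c]pyridin-6-yl acetate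
Conditions: OsO4 (4 mol %), NMO (1.5 equiv), acetone/H2O 4:1, 0 °C → rt; aq Na2SO3; rapid chromatography
Reagents that add atoms: N-methylmorpholine N-oxide, C[N+]1([O-])CCOCC1; water, O; OsO4 (catalytic oxygen carrier), O=[Os](=O)(=O)=O
Why: Upjohn dihydroxylation under cyclic substrate control, in which the bicycle is flat and the alkene faces differ only in the C6 substituents, so OsO4 adds anti to the allylic C–O bond (Kishi's empirical rule, reinforced by the acetyl group lying over that face) and places the new 5-OH trans to 6-OAc with CH2OH cis to it; the descriptor is 5S here and becomes 5R once CH2OH is oxidised.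

Step 8
Reactants: 12 diol
Product: 14 (5R,6S)-6-acetoxy-3-chloro-5-hydroxy-6-methyl-7-oxo-6,7-dihydro-5H-cyclopenta[c]pyridine-5-carboxylic acid, via hydroxy aldehyde 13 (not isolated)
Conditions: TEMPO (10 mol %), NaClO2 (2.5 equiv), NaOCl (5 mol %), MeCN / NaH2PO4–Na2HPO4 buffer pH 6.7, rt; acidify to pH 3–4, extract, use at once
Reagents that add atoms: sodium chlorite, [Na+].[O-]Cl=O
Why: TEMPO/chlorite oxidation (oxoammonium oxidation to the aldehyde, then a Pinnick-type step) takes only the primary alcohol to the acid at near-neutral pH, so the tertiary alcohol, the acetate and the β-hydroxy ketone (retro-aldol) are not disturbed and no C–C cleavage of the glycol occurs.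

Step 9
Reactants: 14 hydroxy acid
Product: 15 methyl (5R,6S)-6-acetoxy-3-chloro-5-hydroxy-6-methyl-7-oxo-6,7-dihydro-5H-cyclopenta[c]pyridine-5-carboxylate
Conditions: TMSCHN2 (1.3 equiv), toluene/MeOH 4:1, 0 °C
Reagents that add atoms: (trimethylsilyl)diazomethane, C[Si](C)(C)C=[N+]=[N-]
Why: Diazoalkane O-methylation of the carboxylic acid is fast and base-free, so it avoids decarboxylation of the pyridylacetic-type acid, acetate migration and retro-aldol, and the tertiary alcohol is not methylated.

### Fragment C (dienylstannane)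

Step 10
Reactants: 16 (S)-2-methylbutan-1-ol
Product: 17 (S)-2-methylbutanal
Conditions: TEMPO (1 mol %), KBr (10 mol %), aq NaOCl (1.1 equiv, NaHCO3, pH 9.5), CH2Cl2/H2O, 0 °C; careful distillation
Reagents that add atoms: none
Why: Anelli oxidation stops at the aldehyde within minutes at 0 °C, fast enough that the chiral-pool α-stereocentre is not racemised.

Step 11
Reactants: 17 (S)-2-methylbutanal
Product: 18 ethyl (2E,4S)-2,4-dimethylhex-2-enoate
Conditions: Ph3P=C(Me)CO2Et (1.15 equiv), CH2Cl2, rt, 16 h
Reagents that add atoms: ethyl 2-(triphenylphosphoranylidene)propanoate, CCOC(=O)C(C)=P(c1ccccc1)(c1ccccc1)c1ccccc1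
Why: Wittig olefination with a stabilised, non-basic ylide gives the E trisubstituted enoate (≥95:5) and leaves the adjacent stereocentre intact.

Step 12
Reactants: 18 enoate
Product: 19 (2E,4S)-2,4-dimethylhex-2-en-1-ol
Conditions: iBu2AlH (DIBAL-H, 2.3 equiv), CH2Cl2, −78 → 0 °C; aq KNaC4H4O6
Reagents that add atoms: none
Why: Clean 1,2-reduction of the enoate to the allylic alcohol by an aluminium hydride, with no change of alkene geometry or of the stereocentre.

Step 13
Reactants: 19 allylic alcohol
Product: 20 (2E,4S)-2,4-dimethylhex-2-enal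
Conditions: MnO2 (15 equiv), CH2Cl2, rt
Reagents that add atoms: none
Why: Selective heterogeneous allylic oxidation with MnO2 under neutral conditions gives the enal without E/Z isomerisation.

Step 14
Reactants: 20 enal
Product: 21 (3E,5S)-1,1-dibromo-3,5-dimethylhepta-1,3-diene
Conditions: CBr4 (2 equiv), PPh3 (4 equiv), CH2Cl2, 0 °C
Reagents that add atoms: carbon tetrabromide, BrC(Br)(Br)Br
Why: First stage of the Corey–Fuchs homologation (Wittig-type dibromoolefination), which works well on enals where basic diazophosphonate methods give conjugate-addition by-products.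

Step 15
Reactants: 21 dibromodiene
Product: 23 (3E,5S)-3,5-dimethylhept-3-en-1-yne, via lithium acetylide 22 (not isolated)
Conditions: n-BuLi (2.2 equiv), THF, −78 → 0 °C; H2O; careful concentration (volatile)
Reagents that add atoms: none
Why: Second stage of the Corey–Fuchs reaction (Br/Li exchange, Fritsch–Buttenberg–Wiechell-type rearrangement and deprotonation to the acetylide) gives the terminal enyne on protonation with the trisubstituted alkene untouched.

Step 16
Reactants: 23 enyne
Product: 24 tributyl[(1E,3E,5S)-3,5-dimethylhepta-1,3-dien-1-yl]stannane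
Conditions: Bu3SnH (1.1 equiv), PdCl2(PPh3)2 (2 mol %), THF, 0 °C → rt; Et3N-deactivated silica
Reagents that add atoms: tributyltin hydride, CCCC[SnH](CCCC)CCCC
Why: Palladium-catalysed syn-hydrostannation (the precatalyst is reduced by the stannane to zerovalent palladium) sets the E C1′=C2′ alkene, and the methyl-branched sp2 carbon next to the alkyne directs tin to the terminal carbon.

### Endgame

Step 17
Reactants: 15 chloropyridine core ester; 24 dienylstannane (1.3 equiv)
Product: 25 methyl (5R,6S)-6-acetoxy-3-[(1E,3E,5S)-3,5-dimethylhepta-1,3-dien-1-yl]-5-hydroxy-6-methyl-7-oxo-6,7-dihydro-5H-cyclopenta[c]pyridine-5-carboxylate (target)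
Conditions: Pd(PPh3)4 (8 mol %), 1,4-dioxane, 95 °C, argon, dark
Reagents that add atoms: none
Why: Stille coupling, in which the C–Cl bond lies α to nitrogen and para to the acyl-bearing carbon and so adds readily to zerovalent palladium, transmetalation and reductive elimination retain the diene geometry, and the base-free medium spares the acetate, the methyl ester and the retro-aldol-prone β-hydroxy ketone, so all stereocentres are kept.

## Compound list
1 | 5-bromo-2-chloropyridine | Clc1ccc(Br)cn1 | starting material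
2 | 4-lithio-5-bromo-2-chloropyridine | [Li]c1cc(Cl)ncc1Br | intermediate
3 | 1-(5-bromo-2-chloropyridin-4-yl)ethan-1-one | CC(=O)c1cc(Cl)ncc1Br | intermediate
4 | (R)-lactic acid | C[C@@H](O)C(=O)O | starting material
5 | (2R,5R)-2-tert-butyl-5-methyl-1,3-dioxolan-4-one | C[C@H]1O[C@@H](C(C)(C)C)OC1=O | intermediate
6 | lithium (2R)-2-tert-butyl-5-methyl-1,3-dioxol-4-olate (enolate of 5) | CC1=C(O[Li])O[C@H](C(C)(C)C)O1 | intermediate
7 | (2R,5S)-5-[1-(5-bromo-2-chloropyridin-4-yl)-1-hydroxyethyl]-2-tert-butyl-5-methyl-1,3-dioxolan-4-one (carbinol epimers) | C[C@@]1(C(C)(O)c2cc(Cl)ncc2Br)O[C@@H](C(C)(C)C)OC1=O | intermediate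
8 | (2R,5S)-5-[1-(5-bromo-2-chloropyridin-4-yl)ethenyl]-2-tert-butyl-5-methyl-1,3-dioxolan-4-one | C[C@@]1(C(=C)c2cc(Cl)ncc2Br)O[C@@H](C(C)(C)C)OC1=O | intermediate
9 | pyridin-3-yllithium from Br/Li exchange of 8 | C[C@@]1(C(=C)c2cc(Cl)ncc2[Li])O[C@@H](C(C)(C)C)OC1=O | intermediate
10 | (6S)-3-chloro-6-hydroxy-6-methyl-5-methylidene-5,6-dihydro-7H-cyclopenta[c]pyridin-7-one | Clc1cc2c(cn1)C(=O)[C@@](C)(O)C2=C | intermediate
11 | (6S)-3-chloro-6-methyl-5-methylidene-7-oxo-6,7-dihydro-5H-cyclopenta[c]pyridin-6-yl acetate | Clc1cc2c(cn1)C(=O)[C@@](C)(OC(C)=O)C2=C | intermediate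
12 | (5S,6S)-3-chloro-5-hydroxy-5-(hydroxymethyl)-6-methyl-7-oxo-6,7-dihydro-5H-cyclopenta[c]pyridin-6-yl acetate | Clc1cc2c(cn1)C(=O)[C@@](C)(OC(C)=O)[C@@]2(O)CO | intermediate
13 | (5R,6S)-3-chloro-5-formyl-5-hydroxy-6-methyl-7-oxo-6,7-dihydro-5H-cyclopenta[c]pyridin-6-yl acetate | Clc1cc2c(cn1)C(=O)[C@@](C)(OC(C)=O)[C@@]2(O)C=O | intermediate
14 | (5R,6S)-6-acetoxy-3-chloro-5-hydroxy-6-methyl-7-oxo-6,7-dihydro-5H-cyclopenta[c]pyridine-5-carboxylic acid | Clc1cc2c(cn1)C(=O)[C@@](C)(OC(C)=O)[C@@]2(O)C(=O)O | intermediate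
15 | methyl (5R,6S)-6-acetoxy-3-chloro-5-hydroxy-6-methyl-7-oxo-6,7-dihydro-5H-cyclopenta[c]pyridine-5-carboxylate | Clc1cc2c(cn1)C(=O)[C@@](C)(OC(C)=O)[C@@]2(O)C(=O)OC | intermediate
16 | (S)-2-methylbutan-1-ol | CC[C@H](C)CO | starting material
17 | (S)-2-methylbutanal | CC[C@H](C)C=O | intermediate
18 | ethyl (2E,4S)-2,4-dimethylhex-2-enoate | CC[C@H](C)/C=C(C)/C(=O)OCC | intermediate
19 | (2E,4S)-2,4-dimethylhex-2-en-1-ol | CC[C@H](C)/C=C(C)/CO | intermediate
20 | (2E,4S)-2,4-dimethylhex-2-enal | CC[C@H](C)/C=C(C)/C=O | intermediate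
21 | (3E,5S)-1,1-dibromo-3,5-dimethylhepta-1,3-diene | CC[C@H](C)/C=C(C)/C=C(Br)Br | intermediate
22 | lithium (3E,5S)-3,5-dimethylhept-3-en-1-yn-1-ide | CC[C@H](C)/C=C(C)/C#C[Li] | intermediate
23 | (3E,5S)-3,5-dimethylhept-3-en-1-yne | CC[C@H](C)/C=C(C)/C#C | intermediate
24 | tributyl[(1E,3E,5S)-3,5-dimethylhepta-1,3-dien-1-yl]stannane | CC[C@H](C)/C=C(C)/C=C/[Sn](CCCC)(CCCC)CCCC | intermediate
25 | methyl (5R,6S)-6-acetoxy-3-[(1E,3E,5S)-3,5-dimethylhepta-1,3-dien-1-yl]-5-hydroxy-6-methyl-7-oxo-6,7-dihydro-5H-cyclopenta[c]pyridine-5-carboxylate | CC[C@H](C)/C=C(C)/C=C/c1cc2c(cn1)C(=O)[C@@](C)(OC(C)=O)[C@@]2(O)C(=O)OC | target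

## Totals and risks
Total step count: 17.
Longest linear sequence: 9 (step 1 or 2, then steps 3–9, then step 17). The side-chain branch is 8 steps (steps 10–17).

**Step 3 (key aldol).**
- Risk: the acetylpyridine is acidic and ortho-hindered. Proton transfer to the enolate or retro-aldol of the congested adduct may cut the yield.
- The fallback sets out from 1 and 5 and comes back at 7. It replaces the enolisable ketone by a non-enolisable aldehyde and builds the methyl carbinol afterwards.
- Quenching 2 with DMF gives 5-bromo-2-chloroisonicotinaldehyde F1.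
- Enolate 6 adds to F1 at −78 °C on the same face, anti to tert-butyl. This gives the secondary aldol (2R,5S)-5-[(5-bromo-2-chloropyridin-4-yl)(hydroxy)methyl]-2-tert-butyl-5-methyl-1,3-dioxolan-4-one F2.
- Dess–Martin periodinane oxidises F2 to the non-enolisable ketone (2R,5S)-5-(5-bromo-2-chloroisonicotinoyl)-2-tert-butyl-5-methyl-1,3-dioxolan-4-one F3.
- MeMgBr/CeCl3 at −78 °C adds to the ketone faster than to the hindered lactone and gives 7.

**Step 5 (Parham cyclisation).**
- Risk: n-BuLi may attack the lactone, the vinylpyridine or the chloropyridine ring, or the product ketone may be over-added.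
- The fallback sets out from 8 and comes back at 10. It closes the same C7–C7a bond with a non-basic chromium organometallic onto an aldehyde.
- K2CO3 in MeOH opens the dioxolanone to methyl (2S)-3-(5-bromo-2-chloropyridin-4-yl)-2-hydroxy-2-methylbut-3-enoate F4.
- TESOTf/2,6-lutidine gives its triethylsilyl ether F5.
- iBu2AlH at −78 °C stops at (2S)-3-(5-bromo-2-chloropyridin-4-yl)-2-methyl-2-(triethylsilyloxy)but-3-enal F6.
- An intramolecular Nozaki–Hiyama–Kishi reaction (CrCl2, catalytic NiCl2, DMF, rt to 50 °C) gives (6S)-3-chloro-6-methyl-5-methylidene-6-(triethylsilyloxy)-6,7-dihydro-5H-cyclopenta[c]pyridin-7-ol F7. Either C7 epimer serves.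
- Dess–Martin periodinane gives (6S)-3-chloro-6-methyl-5-methylidene-6-(triethylsilyloxy)-5,6-dihydro-7H-cyclopenta[c]pyridin-7-one F8.
- HF·pyridine in THF frees 10.

**Step 7 (dihydroxylation).**
- Risk: the face selectivity between acetoxy and methyl may be only moderate, and the acetate may migrate to the cis CH2OH.
- The fallback sets out from 10 and comes back at 12. It uses a bulky ether as the directing group and masks the new glycol while the acetate is installed.
- TBSOTf/2,6-lutidine gives (6S)-6-(tert-butyldimethylsilyloxy)-3-chloro-6-methyl-5-methylidene-5,6-dihydro-7H-cyclopenta[c]pyridin-7-one F9.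
- OsO4/NMO attacks anti to the silyl ether and gives (5S,6S)-6-(tert-butyldimethylsilyloxy)-3-chloro-5-hydroxy-5-(hydroxymethyl)-6-methyl-5,6-dihydro-7H-cyclopenta[c]pyridin-7-one F10.
- 2,2-Dimethoxypropane/PPTS gives the spiro-acetonide silyl ether F11.
- TBAF/AcOH gives the 6-hydroxy spiro-acetonide F12.
- Ac2O/DMAP gives the 6-acetoxy spiro-acetonide F13.
- 80% aqueous AcOH at rt releases 12, which is oxidised at once as in step 8.

## Further compounds
F1 | step 3 | 5-bromo-2-chloroisonicotinaldehyde | O=Cc1cc(Cl)ncc1Br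
F2 | step 3 | (2R,5S)-5-[(5-bromo-2-chloropyridin-4-yl)(hydroxy)methyl]-2-tert-butyl-5-methyl-1,3-dioxolan-4-one (carbinol epimers) | C[C@@]1(C(O)c2cc(Cl)ncc2Br)O[C@@H](C(C)(C)C)OC1=O
F3 | step 3 | (2R,5S)-5-(5-bromo-2-chloroisonicotinoyl)-2-tert-butyl-5-methyl-1,3-dioxolan-4-one | C[C@@]1(C(=O)c2cc(Cl)ncc2Br)O[C@@H](C(C)(C)C)OC1=O
F4 | step 5 | methyl (2S)-3-(5-bromo-2-chloropyridin-4-yl)-2-hydroxy-2-methylbut-3-enoate | COC(=O)[C@@](C)(O)C(=C)c1cc(Cl)ncc1Br
F5 | step 5 | methyl (2S)-3-(5-bromo-2-chloropyridin-4-yl)-2-methyl-2-(triethylsilyloxy)but-3-enoate | COC(=O)[C@@](C)(O[Si](CC)(CC)CC)C(=C)c1cc(Cl)ncc1Br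
F6 | step 5 | (2S)-3-(5-bromo-2-chloropyridin-4-yl)-2-methyl-2-(triethylsilyloxy)but-3-enal | O=C[C@@](C)(O[Si](CC)(CC)CC)C(=C)c1cc(Cl)ncc1Br
F7 | step 5 | (6S)-3-chloro-6-methyl-5-methylidene-6-(triethylsilyloxy)-6,7-dihydro-5H-cyclopenta[c]pyridin-7-ol (C7 epimers) | Clc1cc2c(cn1)C(O)[C@@](C)(O[Si](CC)(CC)CC)C2=C
F8 | step 5 | (6S)-3-chloro-6-methyl-5-methylidene-6-(triethylsilyloxy)-5,6-dihydro-7H-cyclopenta[c]pyridin-7-one | Clc1cc2c(cn1)C(=O)[C@@](C)(O[Si](CC)(CC)CC)C2=C
F9 | step 7 | (6S)-6-(tert-butyldimethylsilyloxy)-3-chloro-6-methyl-5-methylidene-5,6-dihydro-7H-cyclopenta[c]pyridin-7-one | Clc1cc2c(cn1)C(=O)[C@@](C)(O[Si](C)(C)C(C)(C)C)C2=C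
F10 | step 7 | (5S,6S)-6-(tert-butyldimethylsilyloxy)-3-chloro-5-hydroxy-5-(hydroxymethyl)-6-methyl-5,6-dihydro-7H-cyclopenta[c]pyridin-7-one | Clc1cc2c(cn1)C(=O)[C@@](C)(O[Si](C)(C)C(C)(C)C)[C@@]2(O)CO
F11 | step 7 | spiro-acetonide silyl ether (isopropylidene acetal of F10) | Clc1cc2c(cn1)C(=O)[C@@](C)(O[Si](C)(C)C(C)(C)C)[C@@]23COC(C)(C)O3
F12 | step 7 | 6-hydroxy spiro-acetonide (desilylated F11) | Clc1cc2c(cn1)C(=O)[C@@](C)(O)[C@@]23COC(C)(C)O3
F13 | step 7 | 6-acetoxy spiro-acetonide (acetate of F12) | Clc1cc2c(cn1)C(=O)[C@@](C)(OC(C)=O)[C@@]23COC(C)(C)O3
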